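A direct plan would bridge two preformed acylphloroglucinols with formaldehyde: 1-(2,4,6-trihydroxyphenyl)butan-1-one A1 would be condensed with two equivalents of aspidinol A2 and aqueous formaldehyde under base. Its weakest step would be this mixed double methylene bridging, because both phenols would compete for the same quinone methide and A2 would also couple with itself to methylenebis(aspidinol) A3, so that a statistical mixture would result. The second weakness would be the reversibility of such bridges (retro-Friedel–Crafts exchange of benzyl units in acid or alkali), which would scramble mono- and bis-bridged products during the reaction.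

Ring A (C1 butanoyl; C2, C4, C6 hydroxyl; C3, C5 bridges) is a cyclised 1,3,5-tricarbonyl chain, and each ring B has its C2' hydroxyl ortho to the bridge. The route therefore builds ring A last by a [5+1] disconnection at C1–C2 and C1–C6: both arms are joined to dimethyl 3-oxopentanedioate as coumarins, so that each bridge carbon is C4 of a lactone whose carbonyl is C2 or C6 of ring A. In the key step the bis-lactone acylates nonane-4,6-dione twice at its central carbon and loss of one butanoyl aromatises ring A, freeing both C2' phenols. No methylene transfer between phenols occurs, so neither statistical coupling nor scrambling can arise.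

Key step: step 6

Remark: ring A is numbered C1 (butanoyl) to C6 and each ring B C1' (bridge), C2' (OH), C3' (butanoyl), C4' (OH), C5' (CH3), C6' (OCH3); compounds 1, 6 and 10 are taken as commercial; the target has no stereocentre.

Step 1
Reactants: 1 2-methylbenzene-1,3,5-triol
Product: 2 1-(2,4,6-trihydroxy-3-methylphenyl)butan-1-one
Conditions: PrCOCl (1.05 equiv), AlCl3 (3.5 equiv), PhNO2–CH2Cl2, 0 → 45 °C; 1 M HCl
Reagents that add atoms: butanoyl chloride CCCC(=O)Cl
Why: Friedel–Crafts C-acylation of the triphenol at one of its two equivalent free positions, after which the acyl group deactivates the ring against a second acylation.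

Step 2
Reactants: 2 1-(2,4,6-trihydroxy-3-methylphenyl)butan-1-one
Product: 3 1-(2,6-dihydroxy-4-methoxy-3-methylphenyl)butan-1-one (aspidinol)
Conditions: Me2SO4 (1.0 equiv), K2CO3 (1.0 equiv), acetone, rt
Reagents that add atoms: dimethyl sulfate COS(=O)(=O)OC
Why: Chelation-controlled Williamson O-methylation, in which one equivalent of weak base ionises the hydroxyl para to the ketone, the most acidic one and the only one that cannot share the hydrogen bond to the carbonyl, so that the methyl ether ends next to the C-methyl group as in ring B.

Step 3
Reactants: 3 1-(2,6-dihydroxy-4-methoxy-3-methylphenyl)butan-1-one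
Product: 5 3-butanoyl-2,4-dihydroxy-6-methoxy-5-methylbenzaldehyde, via chloro(methoxy)methyl arene 4 (not isolated)
Conditions: Cl2CHOMe (1.5 equiv), TiCl4 (3 equiv), CH2Cl2, −10 °C → rt; then 1 M HCl
Reagents that add atoms: dichloromethyl methyl ether COC(Cl)Cl; water O
Why: Rieche formylation (electrophilic aromatic substitution by the TiCl4-activated dichloromethyl ether, then hydrolysis of chloro ether 4) at the only unsubstituted ring carbon, ortho to a titanium phenoxide; a Lewis-acid method is preferred to the Vilsmeier reagent, which can attack the alpha-methylene of a 2-hydroxyaryl ketone (chromone formation).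

Step 4
Reactants: 5 3-butanoyl-2,4-dihydroxy-6-methoxy-5-methylbenzaldehyde, 6 dimethyl 3-oxopentanedioate
Product: 8 3,3'-carbonylbis(8-butanoyl-7-hydroxy-5-methoxy-6-methyl-2H-chromen-2-one), via mono-coumarin keto ester 7 (not isolated)
Conditions: 5 (2.05 equiv), piperidine (0.3 equiv), AcOH (0.3 equiv), EtOH, reflux
Reagents that add atoms: none
Why: Twofold Knoevenagel condensation of the keto diester with the salicylaldehyde, each followed by lactonisation (coumarin synthesis, the usual access to 3,3'-carbonylbiscoumarins); because C6' is already a methyl ether only the C2' hydroxyl can close the lactone, so each future bridge carbon becomes C4 of a coumarin.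

Step 5
Reactants: 8 3,3'-carbonylbis(8-butanoyl-7-hydroxy-5-methoxy-6-methyl-2H-chromen-2-one)
Product: 9 3,3'-carbonylbis(8-butanoyl-7-hydroxy-5-methoxy-6-methyl-3,4-dihydro-2H-chromen-2-one) (mixture of rac and meso forms and enol tautomers)
Conditions: H2 (1 atm), Pd/C (10% palladium on carbon), THF–EtOAc, rt; filtered and used without chromatography
Reagents that add atoms: none
Why: Catalytic hydrogenation of the two electron-poor C3=C4 double bonds of the 3-acylcoumarins under neutral conditions, which should leave the chelated aryl ketones intact; the two new alpha stereocentres are labile (enolisable beta-keto lactone) and are removed in step 6.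

Step 6
Reactants: 9 3,3'-carbonylbis(8-butanoyl-7-hydroxy-5-methoxy-6-methyl-3,4-dihydro-2H-chromen-2-one), 10 nonane-4,6-dione
Product: 14 1-{3,5-bis[(3-butanoyl-2,4-dihydroxy-6-methoxy-5-methylphenyl)methyl]-2,4,6-trihydroxyphenyl}butan-1-one (CNP0264591.0), via acyl-transfer adduct 11 (not isolated), via pyranone 12 (not isolated), via triketo ester 13 (not isolated)
Conditions: 10 (1.5 equiv), DBU (6 equiv), THF, 50 °C; then NaOMe (12 equiv), MeOH, 65 °C; then 1 M HCl, 0 °C
Reagents that add atoms: none
Why: Proposed new method: DBU turns the beta-keto aryl lactone 9 into its enolate, which opens by E1cB to an acylketene (the leaving aryloxide is stabilised by the ortho butanoyl group) that acylates the enolate of 10 at carbon, O-acylation being reversible by the same path, to give 11; the second lactone is then consumed within the molecule, by the C2 enol oxygen to give pyranone 12 or directly by C1, and NaOMe brings both lines together by removing one butanoyl group from C1 (retro-Claisen, methyl butanoate) and reopening 12 to keto ester 13, whose C1 enolate attacks the C6 ester before the trione tautomerises to the phenol. The closest known reaction types are the base-induced Claisen cyclisation of 3,5,7-trioxoalkanoates and of 6-(2-oxoalkyl)-4-hydroxypyran-2-ones to acylphloroglucinols, the acyl transfer of aryl beta-keto esters through acylketenes and the acylation–deacylation of beta-diketones, which have not been joined in a [5+1] annulation that places a fully substituted ring between two finished arenes. Ring A closes as a six-membered carbocycle by 6-exo-trig attack of C1 on the C6 carbonyl (Dieckmann mode) after the C1–C2 bond has been formed between the two reactants. No stereocentre is formed, and the two labile centres of 9 (C3 and C5 of ring A) become sp2. The step needs Claisen and not aldol ring closure, and it needs to lose exactly one acyl group: the arylmethyl groups on C3 and C5 leave an aldol adduct no way to aromatise, so that mode stays reversible, and because both acyl groups of 10 are butanoyl either cleavage gives the same ring A, in which the symmetry of 9 puts the butanoyl group between two of the new hydroxyls. The ring B ketones are chelated to phenoxides and are poorly acidic, so that enolisation at their alpha carbon (Baker–Venkataraman attack on the neighbouring lactone) should not compete with the E1cB opening.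

**Compound list**

1 | 2-methylbenzene-1,3,5-triol | Cc1c(O)cc(O)cc1O | starting material
2 | 1-(2,4,6-trihydroxy-3-methylphenyl)butan-1-one | CCCC(=O)c1c(O)cc(O)c(C)c1O | intermediate
3 | 1-(2,6-dihydroxy-4-methoxy-3-methylphenyl)butan-1-one (aspidinol) | CCCC(=O)c1c(O)cc(OC)c(C)c1O | intermediate
4 | 1-{3-[chloro(methoxy)methyl]-2,6-dihydroxy-4-methoxy-5-methylphenyl}butan-1-one (racemic, transient) | CCCC(=O)c1c(O)c(C(Cl)OC)c(OC)c(C)c1O | intermediate (not isolated)
5 | 3-butanoyl-2,4-dihydroxy-6-methoxy-5-methylbenzaldehyde | CCCC(=O)c1c(O)c(C=O)c(OC)c(C)c1O | intermediate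
6 | dimethyl 3-oxopentanedioate | COC(=O)CC(=O)CC(=O)OC | starting material
7 | methyl 3-(8-butanoyl-7-hydroxy-5-methoxy-6-methyl-2-oxo-2H-chromen-3-yl)-3-oxopropanoate | COC(=O)CC(=O)c1cc2c(OC)c(C)c(O)c(C(=O)CCC)c2oc1=O | intermediate (not isolated)
8 | 3,3'-carbonylbis(8-butanoyl-7-hydroxy-5-methoxy-6-methyl-2H-chromen-2-one) | O=C(c1cc2c(OC)c(C)c(O)c(C(=O)CCC)c2oc1=O)c1cc2c(OC)c(C)c(O)c(C(=O)CCC)c2oc1=O | intermediate
9 | 3,3'-carbonylbis(8-butanoyl-7-hydroxy-5-methoxy-6-methyl-3,4-dihydro-2H-chromen-2-one) (both C3 centres labile; mixture) | O=C(C1Cc2c(OC)c(C)c(O)c(C(=O)CCC)c2OC1=O)C1Cc2c(OC)c(C)c(O)c(C(=O)CCC)c2OC1=O | intermediate (key-step precursor)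
10 | nonane-4,6-dione | CCCC(=O)CC(=O)CCC | starting material
11 | 3-{2-[(3-butanoyl-2,4-dihydroxy-6-methoxy-5-methylphenyl)methyl]-4-butanoyl-3,5-dioxooctanoyl}-8-butanoyl-7-hydroxy-5-methoxy-6-methyl-3,4-dihydro-2H-chromen-2-one (stereoisomers and enol forms) | CCCC(=O)C(C(=O)CCC)C(=O)C(Cc1c(O)c(C(=O)CCC)c(O)c(C)c1OC)C(=O)C1Cc2c(OC)c(C)c(O)c(C(=O)CCC)c2OC1=O | intermediate (not isolated)
12 | 5-{3,5-bis[(3-butanoyl-2,4-dihydroxy-6-methoxy-5-methylphenyl)methyl]-4-hydroxy-2-oxo-2H-pyran-6-yl}nonane-4,6-dione | CCCC(=O)C(C(=O)CCC)c1oc(=O)c(Cc2c(O)c(C(=O)CCC)c(O)c(C)c2OC)c(O)c1Cc1c(O)c(C(=O)CCC)c(O)c(C)c1OC | intermediate (not isolated)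
13 | methyl 2,4-bis[(3-butanoyl-2,4-dihydroxy-6-methoxy-5-methylphenyl)methyl]-3,5,7-trioxodecanoate (stereoisomers and enol forms) | COC(=O)C(Cc1c(O)c(C(=O)CCC)c(O)c(C)c1OC)C(=O)C(Cc1c(O)c(C(=O)CCC)c(O)c(C)c1OC)C(=O)CC(=O)CCC | intermediate (not isolated)
14 | 1-{3,5-bis[(3-butanoyl-2,4-dihydroxy-6-methoxy-5-methylphenyl)methyl]-2,4,6-trihydroxyphenyl}butan-1-one (CNP0264591.0; no stereocentres) | CCCC(=O)c1c(O)c(Cc2c(O)c(C(=O)CCC)c(O)c(C)c2OC)c(O)c(Cc2c(O)c(C(=O)CCC)c(O)c(C)c2OC)c1O | target

Total step count: 6. Longest linear sequence: 6 steps (1 → 14); compounds 6 and 10 enter as purchased reagents.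

Steps most likely to fail:

Step 6. The intermolecular acyl transfer may lose to reclosure of the lactone, the sequence may stop at the pyranone because its anion resists methoxide, or the finished bridges may exchange in hot alkoxide. The fallback gives up the construction of ring A and uses known quinone methide chemistry in a directed pairing. It sets out from 3: commercial 1-(2,4,6-trihydroxyphenyl)butan-1-one (A1) would be converted with aqueous formaldehyde and dimethylamine into the bis-Mannich base 1-{3,5-bis[(dimethylamino)methyl]-2,4,6-trihydroxyphenyl}butan-1-one F1. Heating F1 with 3 (2.2 equiv) in dioxane would release the two ortho-quinone methides one after the other, and 3 would add through its only free ring carbon, so that the route is rejoined at 14. Neither partner can couple with itself in this pairing.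

Step 4. The aldehyde 5 is a hindered vinylogous acid, so the condensation may stall at the mono-coumarin stage or revert. The fallback forms each bridge by conjugate addition instead of condensation and needs neither formylation nor hydrogenation. It sets out from 3: a Mannich reaction (aqueous formaldehyde, dimethylamine, EtOH) would give 1-{3-[(dimethylamino)methyl]-2,6-dihydroxy-4-methoxy-5-methylphenyl}butan-1-one F2. Heating F2 (2 equiv) with 6 in toluene would alkylate the keto diester at both alpha carbons through the ortho-quinone methide to give dimethyl 2,4-bis[(3-butanoyl-2,4-dihydroxy-6-methoxy-5-methylphenyl)methyl]-3-oxopentanedioate F3. TsOH in refluxing toluene would then close both lactones, and the route is rejoined at 9.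

Step 2. Methylation may run on to a second hydroxyl or take a hydroxyl ortho to the ketone. The fallback replaces selective methylation by selective demethylation. It sets out from 2: exhaustive methylation (Me2SO4 in excess, K2CO3, acetone, reflux) would give 1-(2,4,6-trimethoxy-3-methylphenyl)butan-1-one F4. BCl3 (excess, CH2Cl2, 0 °C → rt) would then cleave only the two methyl ethers ortho to the ketone through boron chelates and leave the para methyl ether, and the route is rejoined at 3.

Further compounds

F1 | step 6 | 1-{3,5-bis[(dimethylamino)methyl]-2,4,6-trihydroxyphenyl}butan-1-one | CCCC(=O)c1c(O)c(CN(C)C)c(O)c(CN(C)C)c1O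
F2 | step 4 | 1-{3-[(dimethylamino)methyl]-2,6-dihydroxy-4-methoxy-5-methylphenyl}butan-1-one | CCCC(=O)c1c(O)c(CN(C)C)c(OC)c(C)c1O
F3 | step 4 | dimethyl 2,4-bis[(3-butanoyl-2,4-dihydroxy-6-methoxy-5-methylphenyl)methyl]-3-oxopentanedioate | COC(=O)C(Cc1c(O)c(C(=O)CCC)c(O)c(C)c1OC)C(=O)C(Cc1c(O)c(C(=O)CCC)c(O)c(C)c1OC)C(=O)OC
F4 | step 2 | 1-(2,4,6-trimethoxy-3-methylphenyl)butan-1-one | CCCC(=O)c1c(OC)cc(OC)c(C)c1OC
A1 | direct plan | 1-(2,4,6-trihydroxyphenyl)butan-1-one | CCCC(=O)c1c(O)cc(O)cc1O
A2 | direct plan | 1-(2,6-dihydroxy-4-methoxy-3-methylphenyl)butan-1-one (aspidinol) | CCCC(=O)c1c(O)cc(OC)c(C)c1O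
A3 | direct plan | 1,1'-[methylenebis(2,6-dihydroxy-4-methoxy-5-methyl-3,1-phenylene)]di(butan-1-one) | CCCC(=O)c1c(O)c(Cc2c(O)c(C(=O)CCC)c(O)c(C)c2OC)c(OC)c(C)c1O
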